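**Strategy.** Ring A (C1–C5, C10) is made one carbon short, as a trans-fused cyclopentanone in which the C2 carbonyl is bonded directly to the gem-dimethyl carbon C4. The key step inserts C3 between C2 and C4 by a β-oxido carbenoid ring expansion. It exploits the fact that in ring A the C2 oxygen lies between two methylenes (C1, C3), each attached to a quaternary carbon (C10, C4), so the quaternary carbon should migrate. The precursor comes from (+)-verbenone, whose six-membered ring becomes ring B: conjugate allylation sets C10, and a SmI2 fragmentation of the cyclobutane releases C4 as a radical that closes the five-membered ring onto a nitrile. Substrate-controlled reduction at C2 and a Negishi coupling for the (13Z)-enoate finish the route.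

Key step: step 7

Remark: the target SMILES is read as (2R,5S,9S,10S), the normal labdane series with an axial 2β-acetoxy group cis to the C10 methyl. Atoms keep their labdane numbers in all intermediates (ring A: C1–C5, C10; ring B: C5–C10; C17 exocyclic methylene; C20 methyl on C10). Compounds 1, 4 and 18 are taken as commercial.

**Step 1**
Reactants: 1 (1R,5R)-(+)-verbenone
Product: 3 (1R,4R,5R)-4-allyl-4,6,6-trimethylbicyclo[3.1.1]heptan-2-one, via silyl enol ether 2 (not isolated)
Conditions: CH2=CHCH2MgBr, CuBr·SMe2, Me3SiCl, THF, −78 °C; then 1 M HCl, rt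
Reagents that add atoms: allylmagnesium bromide, C=CC[Mg]Br; chlorotrimethylsilane, C[Si](C)(C)Cl (its atoms stay only in 2)
Why: Copper-mediated conjugate allylation of a β,β-disubstituted enone (allylcopper from the Grignard reagent with Me3SiCl activation), in which the allyl group adds to the enone β-carbon (labdane C10) from the face opposite the gem-dimethyl bridge and so fixes the quaternary stereocentre; aqueous acid then cleaves silyl enol ether 2.

**Step 2**
Reactants: 4 2-(tert-butyldimethylsilyloxy)ethanol
Product: 5 2-(tert-butyldimethylsilyloxy)ethyl trifluoromethanesulfonate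
Conditions: Tf2O, 2,6-lutidine, CH2Cl2, −78 °C
Reagents that add atoms: trifluoromethanesulfonic anhydride, O=S(=O)(OS(=O)(=O)C(F)(F)F)C(F)(F)F
Why: O-Sulfonylation of a primary alcohol with triflic anhydride and a hindered pyridine base should give an alkyl triflate reactive enough to alkylate a hindered ketone enolate.

**Step 3**
Reactants: 3 (1R,4R,5R)-4-allyl-4,6,6-trimethylbicyclo[3.1.1]heptan-2-one; 5 2-(tert-butyldimethylsilyloxy)ethyl trifluoromethanesulfonate
Product: 7 4-allyl-3-[2-(tert-butyldimethylsilyloxy)ethyl]-4,6,6-trimethylbicyclo[3.1.1]heptan-2-one (C3 side chain cis to the C4 methyl), via kinetic C3 epimer 6 (not isolated)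
Conditions: LiN(iPr)2, THF, −78 °C; 5, DMPU, −78 to −20 °C; then LiN(iPr)2, 0 °C; AcOH, −78 °C
Reagents that add atoms: none
Why: Enolate C-alkylation followed by deprotonation and kinetic protonation: the bridgehead α-carbon cannot enolise, so only C3 of the bicycle (labdane C9) reacts, and the final protonation of the enolate of 6 from the face opposite the gem-dimethyl bridge should place the side chain cis to the C4 methyl group (labdane C20) whatever the facial course of the alkylation.

**Step 4**
Reactants: 7 4-allyl-3-[2-(tert-butyldimethylsilyloxy)ethyl]-4,6,6-trimethylbicyclo[3.1.1]heptan-2-one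
Product: 10 4-(cyanomethyl) analogue of 7 (nitrile), via aldehyde 8 (not isolated), via aldimine 9 (not isolated)
Conditions: O3, CH2Cl2–MeOH, −78 °C; Me2S; then aq. NH3, I2, THF, rt
Reagents that add atoms: ammonia, N; ozone, [O-][O+]=O (its oxygen stays only in 8)
Why: Ozonolysis of the only alkene with reductive work-up should give aldehyde 8, and iodine in aqueous ammonia oxidises its aldimine 9 to the nitrile (oxidative conversion of an aldehyde into a nitrile), without touching a stereocentre.

**Step 5**
Reactants: 10 nitrile
Product: 12 trans-fused 4-[2-(tert-butyldimethylsilyloxy)ethyl]-1,1,3a-trimethyloctahydroindene-2,5-dione (labdane C2 and C8 carbonyls; C2 bonded to C4), via ketimine 11 (not isolated)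
Conditions: SmI2 (4 equiv), HMPA, THF, 0 °C to rt; then 0.5 M HCl, 0 °C
Reagents that add atoms: water, O
Why: Proposed new method: SmI2 should reduce the ketone to a ketyl whose strained cyclobutane bond to the gem-dimethyl carbon breaks (β-scission) to a samarium enolate and a tertiary radical at labdane C4, which adds 5-exo-dig to the nitrile carbon (C2) held on the trans-disposed neighbouring carbon C10; a second SmI2 reduces the iminyl radical and dilute acid hydrolyses ketimine 11, so the trans ring fusion follows from the C5/C10 relation set in step 1. The closest known reaction types are the SmI2 ketyl fragmentation of cyclobutyl and cyclopropyl ketones with radical trapping and the tin hydride 5-exo cyclisation of alkyl radicals onto nitriles.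

**Step 6**
Reactants: 12 diketone
Product: 13 trans-fused 4-[2-(tert-butyldimethylsilyloxy)ethyl]-1,1,3a-trimethyl-5-methyleneoctahydroinden-2-one
Conditions: Ph3PCH3Br, KOtBu, THF, 0 °C to rt
Reagents that add atoms: methyltriphenylphosphonium bromide, [Br-].C[P+](c1ccccc1)(c1ccccc1)c1ccccc1
Why: Wittig methylenation, expected to be site-selective for the cyclohexanone carbonyl (C8) because the cyclopentanone carbonyl (C2) lies between the gem-dimethyl carbon and a neopentyl methylene, the same steric bias that lets a 3-ketone be olefinated beside a 17-ketone in steroids; any epimerisation at C9 under the basic conditions should lead to the same equatorial isomer.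

**Step 7**
Reactants: 13 methylene ketone
Product: 15 12-(tert-butyldimethylsilyloxy)-13,14,15,16-tetranorlabd-8(17)-en-2-one (5α-H, 9α-H, 10β-methyl), via dibromomethyl carbinol 14 (not isolated)
Conditions: CH2Br2, lithium 2,2,6,6-tetramethylpiperidide, THF, −78 °C; then n-BuLi, −78 °C to rt; dilute HCl
Reagents that add atoms: dibromomethane, BrCBr
Why: Dibromomethyllithium, made in the flask from CH2Br2 and the lithium amide, adds to the C2 carbonyl of 13 to give the alkoxide of 14; bromine–lithium exchange with n-BuLi turns it into a β-oxido carbenoid, and a 1,2-shift of a ring bond from C2 to the carbenoid carbon with loss of bromide gives the ring-enlarged lithium enolate, which is protonated on work-up. The closest known reaction type is the β-oxido carbenoid one-carbon ring expansion of cyclic ketones (Nozaki–Yamamoto homologation), a relative of the Tiffeneau–Demjanov rearrangement. No ring is closed: the five-membered ring C10–C1–C2–C4–C5 grows into six-membered ring A by insertion of C3 between C2 and C4. No stereocentre is formed in the product (the carbinol centre of 14 is lost) and the migrating bond moves with retention, so C5, C9 and C10 are untouched. The step needs regioselectivity between the two α-carbons, quaternary C4 and methylene C1: in this electron-deficient rearrangement the more substituted carbon should migrate preferentially, which places the new methylene between C2 and C4. It also needs chemoselectivity, which is secured because C2 is the only carbonyl group left and the exocyclic alkene and the silyl ether are inert to the carbenoid.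

**Step 8**
Reactants: 15 silyl ether ketone
Product: 16 12-hydroxy-13,14,15,16-tetranorlabd-8(17)-en-2-one
Conditions: Bu4NF, THF, rt
Reagents that add atoms: none
Why: Fluoride-mediated cleavage of the primary silyl ether (desilylation); ketone and alkene should be untouched.

**Step 9**
Reactants: 16 hydroxy ketone
Product: 17 12-iodo-13,14,15,16-tetranorlabd-8(17)-en-2-one
Conditions: I2, PPh3, imidazole, CH2Cl2, 0 °C to rt
Reagents that add atoms: iodine, I-I
Why: Appel-type iodination: the primary alcohol is activated as an alkoxyphosphonium ion and displaced by iodide in an SN2 step.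

**Step 10**
Reactants: 18 methyl but-2-ynoate
Product: 19 methyl (Z)-3-iodobut-2-enoate
Conditions: NaI, AcOH, 110 °C
Reagents that add atoms: sodium iodide, [Na+].[I-]
Why: Hydroiodination of an ynoate: conjugate addition of iodide and anti protonation should give the (Z)-β-iodo enoate in which iodine is cis to the ester group.

**Step 11**
Reactants: 17 iodo ketone; 19 methyl (Z)-3-iodobut-2-enoate
Product: 21 methyl 2-oxolabda-8(17),13Z-dien-15-oate, via alkylzinc iodide 20 (not isolated)
Conditions: Zn dust, LiCl, THF, 40 °C; then 19, Pd(PPh3)4 (5 mol %), THF, rt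
Reagents that add atoms: none
Why: Negishi coupling: zinc inserts into the primary C–I bond to give alkylzinc iodide 20, which tolerates the ketone, and zerovalent palladium couples it with alkenyl iodide 19 with retention of the double-bond geometry, so the chain should end cis to the ester (13Z).

**Step 12**
Reactants: 21 keto ester
Product: 23 2β-hydroxylabda-8(17),13Z-dien-15-oic acid, via hydroxy ester 22 (not isolated)
Conditions: NaBH4, MeOH, 0 °C; then LiOH, THF–H2O, 45 °C; dilute HCl
Reagents that add atoms: lithium hydroxide, [Li+].[OH-]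
Why: Borohydride reduction followed by saponification: hydride should attack the C2 carbonyl from the α face because the β face is blocked by the two syn-axial methyl groups on C4 and C10, which gives the axial 2β-alcohol 22 (substrate control), and LiOH then hydrolyses the methyl ester.

**Step 13**
Reactants: 23 hydroxy acid
Product: 25 (2R,5S,9S,10S)-2-acetoxylabda-8(17),13Z-dien-15-oic acid (target), via mixed anhydride 24 (not isolated)
Conditions: Ac2O, DMAP, pyridine, 40 °C; then H2O–THF, NaHCO3, rt; dilute HCl
Reagents that add atoms: acetic anhydride, CC(=O)OC(C)=O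
Why: DMAP-catalysed acetylation of the hindered axial alcohol; the carboxyl group is converted at the same time into mixed anhydride 24, which mild aqueous base should hydrolyse back to the free acid without touching the secondary acetate.

**Compound list**

1 | (1R,5R)-(+)-verbenone, 4,6,6-trimethylbicyclo[3.1.1]hept-3-en-2-one | CC1=CC(=O)[C@@H]2C[C@H]1C2(C)C | starting material
2 | trimethylsilyl enol ether of 3 (4-allyl-4,6,6-trimethylbicyclo[3.1.1]hept-2-en-2-yl trimethylsilyl ether, allyl anti to the gem-dimethyl bridge) | C[Si](C)(C)OC1=C[C@@](C)(CC=C)[C@H]2C[C@@H]1C2(C)C | intermediate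
3 | (1R,4R,5R)-4-allyl-4,6,6-trimethylbicyclo[3.1.1]heptan-2-one (allyl anti to the gem-dimethyl bridge) | O=C1C[C@@](C)(CC=C)[C@H]2C[C@@H]1C2(C)C | intermediate
4 | 2-(tert-butyldimethylsilyloxy)ethanol | CC(C)(C)[Si](C)(C)OCCO | starting material
5 | 2-(tert-butyldimethylsilyloxy)ethyl trifluoromethanesulfonate | CC(C)(C)[Si](C)(C)OCCOS(=O)(=O)C(F)(F)F | intermediate
6 | C3 epimer of 7 (side chain cis to the allyl group, anti to the gem-dimethyl bridge) | O=C1[C@@H](CCO[Si](C)(C)C(C)(C)C)[C@@](C)(CC=C)[C@H]2C[C@@H]1C2(C)C | intermediate
7 | 4-allyl-3-[2-(tert-butyldimethylsilyloxy)ethyl]-4,6,6-trimethylbicyclo[3.1.1]heptan-2-one; allyl anti to the gem-dimethyl bridge, C3 side chain trans to allyl and cis to the C4 methyl | O=C1[C@H](CCO[Si](C)(C)C(C)(C)C)[C@@](C)(CC=C)[C@H]2C[C@@H]1C2(C)C | intermediate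
8 | aldehyde: 7 with the allyl group cut down to CH2CHO | O=C1[C@H](CCO[Si](C)(C)C(C)(C)C)[C@@](C)(CC=O)[C@H]2C[C@@H]1C2(C)C | intermediate
9 | N-unsubstituted aldimine of 8 | O=C1[C@H](CCO[Si](C)(C)C(C)(C)C)[C@@](C)(CC=N)[C@H]2C[C@@H]1C2(C)C | intermediate
10 | nitrile: 4-(cyanomethyl)-3-[2-(tert-butyldimethylsilyloxy)ethyl]-4,6,6-trimethylbicyclo[3.1.1]heptan-2-one, configuration as in 7 | O=C1[C@H](CCO[Si](C)(C)C(C)(C)C)[C@@](C)(CC#N)[C@H]2C[C@@H]1C2(C)C | intermediate
11 | ketimine: 12 with C2=NH in place of the C2 carbonyl | O=C1CC[C@H]2C(C)(C)C(=N)C[C@]2(C)[C@H]1CCO[Si](C)(C)C(C)(C)C | intermediate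
12 | trans-fused 4-[2-(tert-butyldimethylsilyloxy)ethyl]-1,1,3a-trimethyloctahydroindene-2,5-dione; 7a-H anti to the 3a-methyl, C4 side chain cis to the 3a-methyl (labdane C2 and C8 carbonyls, C3 missing) | O=C1CC[C@H]2C(C)(C)C(=O)C[C@]2(C)[C@H]1CCO[Si](C)(C)C(C)(C)C | intermediate
13 | trans-fused 4-[2-(tert-butyldimethylsilyloxy)ethyl]-1,1,3a-trimethyl-5-methyleneoctahydroinden-2-one, configuration as in 12 | C=C1CC[C@H]2C(C)(C)C(=O)C[C@]2(C)[C@H]1CCO[Si](C)(C)C(C)(C)C | intermediate
14 | 2-(dibromomethyl)-2-hydroxy adduct of 13 (carbinol centre undefined, lost in the rearrangement) | C=C1CC[C@H]2C(C)(C)C(O)(C(Br)Br)C[C@]2(C)[C@H]1CCO[Si](C)(C)C(C)(C)C | intermediate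
15 | 12-(tert-butyldimethylsilyloxy)-13,14,15,16-tetranorlabd-8(17)-en-2-one (5α-H, 9α-H, 10β-methyl) | C=C1CC[C@H]2C(C)(C)CC(=O)C[C@]2(C)[C@H]1CCO[Si](C)(C)C(C)(C)C | intermediate
16 | 12-hydroxy-13,14,15,16-tetranorlabd-8(17)-en-2-one | C=C1CC[C@H]2C(C)(C)CC(=O)C[C@]2(C)[C@H]1CCO | intermediate
17 | 12-iodo-13,14,15,16-tetranorlabd-8(17)-en-2-one | C=C1CC[C@H]2C(C)(C)CC(=O)C[C@]2(C)[C@H]1CCI | intermediate
18 | methyl but-2-ynoate | CC#CC(=O)OC | starting material
19 | methyl (Z)-3-iodobut-2-enoate | C/C(I)=C/C(=O)OC | intermediate
20 | (2-oxo-13,14,15,16-tetranorlabd-8(17)-en-12-yl)zinc iodide | C=C1CC[C@H]2C(C)(C)CC(=O)C[C@]2(C)[C@H]1CC[Zn]I | intermediate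
21 | methyl 2-oxolabda-8(17),13Z-dien-15-oate | C=C1CC[C@H]2C(C)(C)CC(=O)C[C@]2(C)[C@H]1CC/C(C)=C\C(=O)OC | intermediate
22 | methyl 2β-hydroxylabda-8(17),13Z-dien-15-oate | C=C1CC[C@H]2C(C)(C)C[C@@H](O)C[C@]2(C)[C@H]1CC/C(C)=C\C(=O)OC | intermediate
23 | 2β-hydroxylabda-8(17),13Z-dien-15-oic acid | C=C1CC[C@H]2C(C)(C)C[C@@H](O)C[C@]2(C)[C@H]1CC/C(C)=C\C(=O)O | intermediate
24 | acetic 2β-acetoxylabda-8(17),13Z-dien-15-oic anhydride | C=C1CC[C@H]2C(C)(C)C[C@@H](OC(C)=O)C[C@]2(C)[C@H]1CC/C(C)=C\C(=O)OC(C)=O | intermediate
25 | (2R,5S,9S,10S)-2-acetoxylabda-8(17),13Z-dien-15-oic acid (2β-acetoxy) | C=C1CC[C@H]2C(C)(C)C[C@@H](OC(C)=O)C[C@]2(C)[C@H]1CC/C(C)=C\C(=O)O | target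

**Step count and risks**

Total step count: 13. Longest linear sequence: 11 steps (steps 1, 3 to 9 and 11 to 13); steps 2 and 10 prepare the two side fragments.

Steps most likely to fail:

1. Step 5 (proposed new method). The tertiary radical may be quenched, by hydrogen abstraction from THF or by reduction, before it adds to the nitrile, or the ketyl may attack the nitrile itself. The fallback uses known chemistry, sets out from 10 and comes back to the route at 11. Me3SiI (from Me3SiCl and NaI, MeCN, −30 °C) opens the cyclobutyl ketone by iodide attack at the gem-dimethyl carbon to give the silyl enol ether F1. Aqueous work-up hydrolyses it to the γ-iodo ketone F2. Slow addition of Bu3SnH with AIBN in benzene at 80 °C then generates the same tertiary radical under the conditions established for 5-exo cyclisation onto nitriles. The resulting ketimine 11 is hydrolysed to 12 as in step 5.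

2. Step 7 (key step). The wrong ring bond (C1 instead of C4) may migrate, or the hindered ketone may be enolised instead of attacked. The fallback sets out from 13 and comes back at 15. PhSeCH2Li (from (PhSe)2CH2 and n-BuLi, THF, −78 °C) adds to the C2 carbonyl to give the β-hydroxy selenide F3. AgBF4 on alumina in CH2Cl2 then activates selenium as a leaving group and triggers the semipinacol ring enlargement, in which the more substituted carbon migrates.

3. Step 6. Site selectivity between the two carbonyl groups may be poor, or enolisation may outrun olefination. The fallback sets out from 12 and comes back at 13. The less basic and bulkier Me3SiCH2Li–CeCl3 (THF, −78 °C) adds to the less hindered C8 carbonyl to give the β-hydroxysilane F4. KH in THF then effects the Peterson elimination to the exocyclic alkene.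

**Further compounds**

F1 | step 5 | silyl enol ether of F2: 4-(2-iodopropan-2-yl)-3-(cyanomethyl)-3-methyl-2-[2-(tert-butyldimethylsilyloxy)ethyl]cyclohex-1-enyl trimethylsilyl ether | C[Si](C)(C)OC1=CC[C@@H](C(C)(C)I)[C@](C)(CC#N)[C@H]1CCO[Si](C)(C)C(C)(C)C
F2 | step 5 | γ-iodo ketone: 2-{2-[2-(tert-butyldimethylsilyloxy)ethyl]-6-(2-iodopropan-2-yl)-1-methyl-3-oxocyclohexyl}acetonitrile | O=C1CC[C@@H](C(C)(C)I)[C@](C)(CC#N)[C@H]1CCO[Si](C)(C)C(C)(C)C
F3 | step 7 | β-hydroxy selenide: 2-hydroxy-2-(phenylselanylmethyl) adduct of 13 | C=C1CC[C@H]2C(C)(C)C(O)(C[Se]c3ccccc3)C[C@]2(C)[C@H]1CCO[Si](C)(C)C(C)(C)C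
F4 | step 6 | β-hydroxysilane: 5-hydroxy-5-(trimethylsilylmethyl) adduct of 12 | C[Si](C)(C)CC1(O)CC[C@H]2C(C)(C)C(=O)C[C@]2(C)[C@H]1CCO[Si](C)(C)C(C)(C)C
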